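- I started from the solid.

all flasks: Vo 0.10 M
- elm: Dw 0.030 M; temperature 70 °C; the very flask that is asked about, followed so far
- maple: Dw 0.015 M; temperature 65 °C; run made earlier
- flask: Dw 0.0300 M; temperature 70 °C; time 6.0 d

elm run (percent of the Vo charged)

| time / d | Qa / % | Vo / % |
|---|---|---|
| 0.250 | 13 | 39 |
| 0.417 | 24 | 16 |
| 0.625 | 40 | 2 |
| 1.04 | 55 | 2 |
| 1.67 | 64 | 0 |
| 2.50 | 67 | 0 |
| 4.00 | 66 | 0 |

maple run (percent of the Vo charged)

| time / d | Qa / % | Vo / % |
|---|---|---|
| 0.417 | 15 | 26 |
| 0.833 | 38 | 1 |
| 1.25 | 46 | 1 |
| 1.67 | 56 | 2 |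
| 2.00 | 56 | 1 |
| 2.50 | 63 | 2 |
| 3.00 | 60 | 0 |

- delta: at 6.0 d take out 90% of the Qa then present, then wait 3.0 d
- epsilon: at 6.0 d raise the temperature by 10 K, then wait 3.0 d
- beta: change nothing and wait 3.0 d more

- as a solid, counted per litre of solution: Vo
- removed Qa is counted in
- steps that have been proposed: Xo + Dw -> XoDw; Xo <-> Eb; Xo -> Qa; Eb -> Zo; Vo <-> Xo
- at the start none of Vo is in solution

1. Qa, in percent of the Vo first charged, at 6.0 d
2. which option adds most Qa ("none" when 2 percentage points or less is all one gets) (delta / epsilon / beta / none)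
3. Qa present, with what was taken out counted in, in percent of the Vo first charged, after delta
4. Qa present, with what was taken out counted in, in percent of the Vo first charged, after beta

- In elm, Vo had fallen to 2% by 0.625 d, so I took that reading as the crossing at which control passed from dissolving to the consumption of dissolved feed, and I treated the later fall in feed as pseudo-first-order.
- As read from the scattered elm readings, the Qa rate fell from 0.361 d⁻¹ to 0.143 d⁻¹ of the charge across neighbouring intervals, which gave me an estimated decay constant of 1.78 d⁻¹.
- Multiplying it by the time from the crossing to the look gave N = 9.55, which I called the exhaustion number, the count of e-foldings the dissolved feed has passed through by the look.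
- So I reckoned that a share of 0.00712% of the feed at the crossing was left at the look, and I estimated the Qa still to come in elm at 0.0019 percentage points, less than the 2 points that counts; since Xo -> Qa is proposed as one-way, I expected nothing from delta, and with that little feed I expected nothing from epsilon.
- N gives no plateau height and says nothing of a slow store, so I tested it on the elm readings: Qa fell by 1 point between 2.50 d and 4.00 d, with 2 points on each reading, which shows no creep beyond the scatter, and the mean of these two readings gave me 66.5% as my estimate, with "none" as the best option.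
- The forecast gave 67% now, 67.5% after delta, 67.5% after beta and none as best, holding that “nothing remains to feed Qa, barring a small Eb reservoir”.
- The elm flask gave 66.4%, then 66.4% after delta and 66.4% after beta, so the best option was none.

    Xo + Dw → XoDw (k = 1.20 L mol⁻¹ h⁻¹, Ea = 68.0 kJ mol⁻¹)
    Xo ⇌ Eb (K = 0.610, k = 0.0700 h⁻¹, Ea = 123 kJ mol⁻¹, ΔH = −90.0 kJ mol⁻¹)
    Xo → Qa (k = 0.0850 h⁻¹, Ea = 122 kJ mol⁻¹)
    Eb → Zo (k = 0.0450 h⁻¹, Ea = 107 kJ mol⁻¹)
    Vo ⇌ Xo, rate k5*(cs5 - [Xo]) while solid is left; crystals form when [Xo] > cs5 (solubility = 0.0600 M, k = 0.280 h⁻¹)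
    (constants at 70 °C)

- With N at 9.55, beta added 0 points against the 0.0019 points I had reckoned. At 0.193 d Xo went to Qa 2.7 times as fast as to XoDw, and at 6.00 d elm held Qa at 66.4%, more than XoDw at 18.2%.
- For the flask kept at 55 °C, I scaled the constant with 122 kJ mol⁻¹ as a rough estimate and borrowed elm's crossing, which gave 0.252 d⁻¹ and N = 1.35, so I reckoned a share of 25.9% of the feed left at the look; at 6.00 d that computed flask held Xo at 5.13%, Eb at 12.1% and Qa at 43.8%.

The readings are simulated for substances that don't exist; noise was put on by code.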